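The ratio to hold on to was 0.169, protic impurity over starting material in elm, and I built my quick reply on it, against your hunch that the small charge of free catalyst would cost yield.

| setting | elm | birch | cedar |
|---|---|---|---|
| starting material | 0.16 M | 0.16 M | 0.16 M |
| protic impurity | 0.0270 M | 0.0160 M | 0.0210 M |
| free catalyst | 1.4 mM | 1.4 mM | 1.4 mM |
| time | 4.0 h | 4.0 h | 4.0 h |

    starting material + free catalyst ⇌ catalyst intermediate A (K1 = 2.8 L mol⁻¹, k1 = 120 L mol⁻¹ min⁻¹)
    catalyst intermediate A ⇌ catalyst intermediate B (K2 = 1.0, k2 = 13 min⁻¹)
    catalyst intermediate B → free catalyst + target (k3 = 49 min⁻¹)
    starting material + protic impurity → quenched substrate (k4 = 12 L mol⁻¹ min⁻¹)

* which of these there is most of at the end, counted by the starting material in it, elm (catalyst intermediate A / target / starting material / catalyst intermediate B)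
* which of these there is most of at the end, counted by the starting material in it, birch (catalyst intermediate A / target / starting material / catalyst intermediate B)
* which of these there is most of at the end, counted by the starting material in it, cedar (catalyst intermediate A / target / starting material / catalyst intermediate B)
* final amount of the leader among these, as a percentage of the starting material charged, in elm
* final amount of the leader among these, as a percentage of the starting material charged, in birch
* final amount of the leader among these, as a percentage of the starting material charged, in cedar

I froze what stayed nearly constant. While the protic impurity lasted, I held starting material at its charge, which made step 4 pseudo-first-order in the impurity, with a half-life of 0.361 min. On the catalytic path I froze intermediates A and B at steady state. That gave a net passage out of A of 10.3 min⁻¹, and, with free catalyst at its charge and starting material low, a pseudo-first-order constant of 0.0325 min⁻¹, so a half-life of 21.3 min.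

The impurity therefore went faster than the catalytic path by a factor of 59.0, and because starting material was in excess, each equivalent of impurity cost one equivalent of starting material. In birch that left 90.0%, in elm 83.1% and in cedar 86.9%. This is the impurity ceiling, the fraction of charged starting material left for target once the protic impurity has taken its equivalent, which is one minus the ratio of the two charges. The 4.0 h allowed came to 11.3 catalytic half-lives, so I committed to target leading each flask, just under its ceiling.

The forecast gave target 83.1% in elm, 89.9% in birch and 86.8% in cedar, on the ground that “The impurity therefore dies within minutes and removes about one equivalent of starting material”.

The simulation put target in the lead at 83.1% in elm, target at 89.9% in birch and target at 86.8% in cedar. Birch still held 0.056% of its starting material unbound at 4.00 h, so its target stood about that far under its ceiling. The same birch flask read at 1.5 h held 83.0% target, so its ceiling left 7 percentage points still to come, and starting material then stood at 6.96%.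

All constants are those of an exercise; the flask was simulated.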